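- The pitfall with west and north-west is to expect the longer flask to stand higher, as if the excess of right-handed substrate could do nothing but climb with time.

all flasks: racemization catalyst 0.70 mM
- noon: left-handed substrate 0.17 M; right-handed substrate 0.17 M; partner 0.70 M; run made earlier
- dusk: left-handed substrate 0.70 M; right-handed substrate 0.70 M; partner 0.70 M; run made earlier
- west: left-handed substrate 0.35 M; right-handed substrate 0.35 M; partner 0.700 M; time 2.0 min
- north-west: left-handed substrate 0.35 M; right-handed substrate 0.35 M; partner 0.700 M; time 4.0 min

| run | time / min | right-handed substrate / % | left-handed substrate / % |
|---|---|---|---|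
| noon | 0.333 | 37.8 | 6.1 |
| noon | 0.667 | 35.2 | 2.7 |
| noon | 1.00 | 33.0 | 2.7 |
| noon | 1.33 | 32.4 | 2.0 |
| noon | 1.50 | 31.3 | 2.1 |
| noon | 2.00 | 30.9 | 2.2 |
| noon | 2.50 | 29.6 | 0.7 |
| dusk | 0.167 | 44.8 | 21.3 |
| dusk | 0.333 | 42.5 | 18.9 |
| dusk | 0.667 | 42.8 | 19.1 |
| dusk | 1.00 | 41.8 | 19.7 |
| dusk | 1.33 | 40.4 | 20.4 |
| dusk | 2.00 | 40.2 | 21.0 |
| dusk | 2.50 | 40.1 | 21.3 |

(standard deviation of a reading: 0.5 percentage points)

1. the winner by excess of right-handed substrate over left-handed substrate among what is left of the two; "neither" if no more than 2 percentage points parts them (west / north-west / neither)
2. excess of right-handed substrate over left-handed substrate among what is left of the two at the end, west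
3. excess of right-handed substrate over left-handed substrate among what is left of the two at the end, north-west

- partner is single-handed; left-handed substrate and right-handed substrate are mirror images of each other, charged as a racemate, each of them at the stated concentration
- an excess is below zero if the other one leads
- the handed part of partner does not stay in what it makes, so the products of the two hands are mirror images too

- I start with the main step: partner takes both hands, left-handed substrate faster. The first noon reading, as the ratio of the logarithms of what is left of each hand, gives a selectivity factor of about 7.52. By this step by itself the excess climbs, which favours north-west.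
- Next I add that in dusk partner delivers less product than its charge allows. In dusk it covers 0.500 of the substrate charge, yet the fraction reacted is 38.6 %, and the total left stands still, 61.4 % at 0.333 min and 61.4 % at 2.50 min. So in dusk the climb ends early.
- Then I take that burst as finished and reckon with what still moves after it, the turning of one hand into the other by the racemization catalyst. In dusk the left-handed substrate creeps up from 18.9 % to 21.3 % while the excess sinks. I call the fall per minute of the logarithm of the excess, once the total stands still, the fade rate: dusk reads 0.105 min⁻¹.
- West's charge lies at the geometric middle of noon and dusk, so I average their excesses at 2.00 min, 86.7 % and 31.4 %, and commit to 59.0 % for west. Fading from there at the dusk rate gives 47.9 % for north-west, so I expect west to lead by 11 percentage points, more than the margin.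
- The forecast says west, with 63 % and 54 %, both above my figures, holding that “racemization continues with no partner to remove it”.
- The flask gives west, at 71.5 % in west and 65.2 % in north-west, higher than my 59.0 % and 47.9 %.

    partner + left-handed substrate → left-handed product (k = 0.388 M⁻¹ s⁻¹)
    partner + right-handed substrate → right-handed product (k = 0.0442 M⁻¹ s⁻¹)
    left-handed substrate + racemization catalyst ⇌ right-handed substrate + racemization catalyst, rate k3*[racemization catalyst]*[left-handed substrate] forward; the back reaction follows from the equilibrium constant (k = 16.5 M⁻¹ s⁻¹)
    partner + racemization catalyst → spent catalyst (k = 0.491 M⁻¹ s⁻¹)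
    2 partner → self-condensation product (k = 0.103 M⁻¹ s⁻¹)
    racemization catalyst ⇌ dormant form (K = 2.80, k = 0.0264 s⁻¹)

- At the end of west the racemization catalyst stands at 3.69 % of its charge. The fade rate between the two results is 0.0465 min⁻¹, slower than the 0.105 min⁻¹ of dusk. Carried past north-west to the same flask left until 5.0 min, it gives 62.2 %, and that flask stands at 61.8 %.

The runs are simulated for substances that don't exist; scatter was added.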